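## Retrosynthetic overview

1. Prismatomerin ⇒ tricyclic dienol ether (pyran + bridging dihydrofuran acetal + cyclopentadiene unit) + (Z)‑α‑bromo‑p‑coumaric acid. A Pd‑catalysed diene heteroannulation forms C10–C11 and C8–O, building the spiro‑lactone last.
2. Tricyclic dienol ether ⇒ 1‑O‑benzyl‑10‑oxogenipin, by intramolecular transacetalisation with γ‑deprotonation (acetal ring third).
3. Genipin skeleton ⇒ (R)‑6‑benzyloxy‑pyranone + ethyl allenoate by phosphine‑catalysed (3+2) annulation (cyclopentene second); the C4 ester comes from enol triflate carbonylation.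
4. Pyranone ⇒ furfuryl alcohol (Achmatowicz, dynamic kinetic acylation, Pd O‑glycosylation; pyran first).
5. Bromo acid ⇒ 4‑iodophenol + methyl acrylate (Heck, bromination, dehydrobromination, hydrolysis).

Numbering note: atom labels in the text use iridoid numbering (C1 acetal CH, O2, C3=C4–CO2Me, C5/C9 ring‑fusion CH, C6=C7, C8 spiro carbon, C10 O–CH, C11 arylidene‑bearing carbon). Names of bicyclic intermediates use cyclopenta[c]pyran locants (C4a = C5, C7 = C8, C7a = C9).

Assumption: (S)‑BTM is taken to give the (S)‑acyl acetal 3; if the sense is opposite, (R)‑BTM is used (both are commercial).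

## Route

**Step 1**
Reactants: 1 furfuryl alcohol
Product: 2 (±)‑6‑hydroxy‑2H‑pyran‑3(6H)‑one
Conditions: NBS, NaHCO3, NaOAc, THF/H2O 4:1, 0 °C
Reagents that add atoms: water, O
Why: Achmatowicz oxidative ring expansion of a 2‑furylcarbinol gives the pyranone lactol; no stereocontrol is needed because the lactol epimerises freely.

**Step 2**
Reactants: 2 (±)‑6‑hydroxy‑2H‑pyran‑3(6H)‑one
Product: 3 (S)‑6‑(isobutyryloxy)‑2H‑pyran‑3(6H)‑one
Conditions: (i‑PrCO)2O, (S)‑BTM (5 mol %), i‑Pr2NEt, CHCl3, −20 °C
Reagents that add atoms: isobutyric anhydride, CC(C)C(=O)OC(=O)C(C)C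
Why: Dynamic kinetic acylation — the lactol enantiomers interconvert by ring‑opening while the chiral acyl‑isothiouronium acylates one of them faster, fixing the acetal carbon as S.

**Step 3**
Reactants: 3 (S)‑6‑(isobutyryloxy)‑2H‑pyran‑3(6H)‑one
Product: 4 (R)‑6‑(benzyloxy)‑2H‑pyran‑3(6H)‑one
Conditions: BnOH, Pd2(dba)3·CHCl3 (2.5 mol %), PPh3 (10 mol %), CH2Cl2, 0 °C to rt
Reagents that add atoms: benzyl alcohol, OCc1ccccc1
Why: Pd(0)‑catalysed O‑glycosylation (Tsuji–Trost) through the Pd‑π‑allyl pyranone proceeds with net retention by double inversion; the descriptor changes from S to R only because of CIP priorities.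

**Step 4**
Reactants: 4 (R)‑6‑(benzyloxy)‑2H‑pyran‑3(6H)‑one; 5 ethyl buta‑2,3‑dienoate
Product: 6 ethyl (1R,4aS,7aS)‑1‑(benzyloxy)‑4‑oxo‑1,3,4,4a,5,7a‑hexahydrocyclopenta[c]pyran‑7‑carboxylate
Conditions: PPh3 (10 mol %), toluene, 80 °C
Reagents that add atoms: none
Why: Lu phosphine‑catalysed (3+2) annulation — the allenoate α‑carbon adds to the enone β‑carbon anti to the pseudo‑axial OBn and the ring closes cis, which sets C5 and C9 (4aS,7aS) and places the ester on C8.

**Step 5**
Reactants: 6 keto ester
Product: 7 ethyl (1R,4aS,7aS)‑1‑(benzyloxy)‑4‑(trifluoromethanesulfonyloxy)‑1,4a,5,7a‑tetrahydrocyclopenta[c]pyran‑7‑carboxylate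
Conditions: KHMDS, THF, −78 °C; then Comins' reagent, −78 °C
Reagents that add atoms: Comins' reagent, FC(F)(F)S(=O)(=O)N(c1ccc(Cl)cn1)S(=O)(=O)C(F)(F)F
Why: Kinetic enolisation at the unhindered O–CH2 (C3) rather than the ring‑fusion methine, then O‑triflation, gives the C3=C4 enol triflate without touching the stereocentres.

**Step 6**
Reactants: 7 enol triflate ester
Product: 8 (1R,4aS,7aS)‑1‑(benzyloxy)‑7‑(hydroxymethyl)‑1,4a,5,7a‑tetrahydrocyclopenta[c]pyran‑4‑yl trifluoromethanesulfonate
Conditions: DIBAL‑H (2.5 equiv), CH2Cl2, −78 °C; Rochelle salt work‑up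
Reagents that add atoms: none
Why: 1,2‑Reduction of the enoate to the allylic alcohol; the vinyl triflate and the benzyl acetal are inert to DIBAL at −78 °C.

**Step 7**
Reactants: 8 allylic alcohol triflate
Product: 9 methyl (1R,4aS,7aS)‑1‑(benzyloxy)‑7‑(hydroxymethyl)‑1,4a,5,7a‑tetrahydrocyclopenta[c]pyran‑4‑carboxylate (1‑O‑benzylgenipin)
Conditions: Pd(OAc)2 (5 mol %), PPh3, Et3N, CO (1 atm), MeOH/DMF, 50 °C
Reagents that add atoms: carbon monoxide, [C-]#[O+]; methanol, CO
Why: Pd‑catalysed methoxycarbonylation of the vinyl triflate installs the C4 methyl ester; solvent methanol outcompetes the remote primary alcohol.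

**Step 8**
Reactants: 9 1‑O‑benzylgenipin
Product: 10 methyl (1R,4aS,7aS)‑1‑(benzyloxy)‑7‑formyl‑1,4a,5,7a‑tetrahydrocyclopenta[c]pyran‑4‑carboxylate
Conditions: MnO2, CH2Cl2, rt
Reagents that add atoms: none
Why: Chemoselective allylic oxidation to the enal; the enol ether, acetal and ester are untouched.

**Step 9**
Reactants: 10 enal
Product: 11 tricyclic dienol ether, (1S,4aS,7aS) — the cyclopenta[c]pyran‑4‑carboxylate (methyl ester) in which one O atom bridges C1 and the exocyclic CH (C10) attached to C7, with C5=C6 and C7=C10 double bonds (iridoid labels: O10–C10H=C8–C7=C6)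
Conditions: TMSOTf (2.2 equiv), i‑Pr2NEt (3 equiv), CH2Cl2, −78 to 0 °C; purify on Et3N‑deactivated silica
Reagents that add atoms: none
Why: TMSOTf/amine γ‑enolises the enal to the silyl dienol ether and ionises the benzyl acetal (Gassman‑type activation); the dienol oxygen closes the five‑membered acetal ring on the only face that allows cis fusion, inverting C1, and BnOTMS is lost.

**Step 10**
Reactants: 12 4‑iodophenol
Product: 13 4‑iodophenyl acetate
Conditions: Ac2O, pyridine, DMAP (cat.), CH2Cl2, rt
Reagents that add atoms: acetic anhydride, CC(=O)OC(C)=O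
Why: Phenol acetylation; the acetate deactivates the ring so that the later bromination goes only at the alkene.

**Step 11**
Reactants: 13 4‑iodophenyl acetate; 14 methyl acrylate
Product: 15 methyl (E)‑3‑(4‑acetoxyphenyl)acrylate
Conditions: Pd(OAc)2 (1 mol %), P(o‑tol)3 (2 mol %), Et3N, MeCN, 80 °C
Reagents that add atoms: none
Why: Mizoroki–Heck arylation of the acrylate gives the E‑cinnamate by syn insertion and syn β‑hydride elimination.

**Step 12**
Reactants: 15 methyl (E)‑3‑(4‑acetoxyphenyl)acrylate
Product: 16 methyl (2R*,3S*)‑3‑(4‑acetoxyphenyl)‑2,3‑dibromopropanoate (racemic)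
Conditions: Br2, CH2Cl2, 0 °C to rt
Reagents that add atoms: bromine, BrBr
Why: Anti addition of bromine to the alkene; the stereocentres are removed in the next step.

**Step 13**
Reactants: 16 dibromide
Product: 17 methyl (Z)‑3‑(4‑acetoxyphenyl)‑2‑bromoacrylate
Conditions: Et3N (2 equiv), CH2Cl2, rt
Reagents that add atoms: none
Why: E1cB dehydrobromination (loss of the acidic α‑H and the benzylic bromide) gives the thermodynamically preferred Z isomer, with aryl trans to the ester and cis to Br.

**Step 14**
Reactants: 17 bromo ester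
Product: 18 (Z)‑2‑bromo‑3‑(4‑hydroxyphenyl)acrylic acid
Conditions: LiOH·H2O (4 equiv), THF/MeOH/H2O, 0 °C to rt; then 1 M HCl to pH 2
Reagents that add atoms: lithium hydroxide, [Li+].[OH-]
Why: Saponification cleaves both the methyl ester and the aryl acetate; at room temperature this is faster than HBr elimination, so the Z geometry is kept.

**Step 15**
Reactants: 11 tricyclic dienol ether (1.2 equiv); 18 (Z)‑2‑bromo‑3‑(4‑hydroxyphenyl)acrylic acid
Product: 19 prismatomerin (1R,5S,8S,9S,10S; E‑arylidene)
Conditions: 18 premixed with NaHCO3 (3 equiv) and n‑Bu4NCl (1 equiv) in DMF; then 11, Pd(OAc)2 (10 mol %), P(2‑furyl)3 (20 mol %), 60 °C, Ar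
Reagents that add atoms: none
Why: Proposed new method: Pd(0)‑catalysed carbo‑acyloxylation (heteroannulation) of a cyclic 1‑alkoxy‑1,3‑diene by an α‑bromoacrylic acid — Pd(0) inserts into the C–Br bond of 18 with retention of the Z geometry; the vinyl–Pd adds syn across the strained, electron‑rich C8=C10 enol‑ether bond of 11 from its convex face (the other face is covered by the pyran ring), with the vinyl carbon going to C10 (the oxygen‑bearing diene terminus, as in Heck arylation of 2,3‑dihydrofuran) so that Pd sits on C8 as a π‑allyl over C8–C7–C6; inner‑sphere C–O reductive elimination of the tethered carboxylate at C8 on the same face then closes the γ‑lactone (only a cis‑fused γ‑lactone is possible, since attack at C6 would need a seven‑membered ring), forming C10–C11 and C8–O, setting C8 (S) and C10 (S) and leaving C6=C7 and the E‑arylidene in place; the closest known reaction type is the Larock Pd‑catalysed heteroannulation of 1,3‑dienes with functionalised aryl or vinyl halides, not yet shown for dienol‑ether acetals or for making a spiro tertiary allylic C–O bond.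

## Compound list

1 | furfuryl alcohol | OCc1ccco1 | starting material
2 | (±)‑6‑hydroxy‑2H‑pyran‑3(6H)‑one | OC1OCC(=O)C=C1 | intermediate
3 | (S)‑6‑(isobutyryloxy)‑2H‑pyran‑3(6H)‑one | CC(C)C(=O)O[C@@H]1OCC(=O)C=C1 | intermediate
4 | (R)‑6‑(benzyloxy)‑2H‑pyran‑3(6H)‑one | O=C1CO[C@@H](OCc2ccccc2)C=C1 | intermediate
5 | ethyl buta‑2,3‑dienoate | C=C=CC(=O)OCC | starting material
6 | ethyl (1R,4aS,7aS)‑1‑(benzyloxy)‑4‑oxo‑1,3,4,4a,5,7a‑hexahydrocyclopenta[c]pyran‑7‑carboxylate | CCOC(=O)C1=CC[C@@H]2C(=O)CO[C@@H](OCc3ccccc3)[C@H]12 | intermediate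
7 | ethyl (1R,4aS,7aS)‑1‑(benzyloxy)‑4‑(triflyloxy)‑1,4a,5,7a‑tetrahydrocyclopenta[c]pyran‑7‑carboxylate | CCOC(=O)C1=CC[C@@H]2C(OS(=O)(=O)C(F)(F)F)=CO[C@@H](OCc3ccccc3)[C@H]12 | intermediate
8 | (1R,4aS,7aS)‑1‑(benzyloxy)‑7‑(hydroxymethyl)‑1,4a,5,7a‑tetrahydrocyclopenta[c]pyran‑4‑yl triflate | OCC1=CC[C@@H]2C(OS(=O)(=O)C(F)(F)F)=CO[C@@H](OCc3ccccc3)[C@H]12 | intermediate
9 | methyl (1R,4aS,7aS)‑1‑(benzyloxy)‑7‑(hydroxymethyl)‑1,4a,5,7a‑tetrahydrocyclopenta[c]pyran‑4‑carboxylate | OCC1=CC[C@@H]2C(C(=O)OC)=CO[C@@H](OCc3ccccc3)[C@H]12 | intermediate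
10 | methyl (1R,4aS,7aS)‑1‑(benzyloxy)‑7‑formyl‑1,4a,5,7a‑tetrahydrocyclopenta[c]pyran‑4‑carboxylate | O=CC1=CC[C@@H]2C(C(=O)OC)=CO[C@@H](OCc3ccccc3)[C@H]12 | intermediate
11 | tricyclic dienol ether (1S,4aS,7aS; O bridges C1 and C10; C5=C6 and C7=C10) | COC(=O)C1=CO[C@@H]2OC=C3C=C[C@H]1[C@H]23 | intermediate
12 | 4‑iodophenol | Oc1ccc(I)cc1 | starting material
13 | 4‑iodophenyl acetate | CC(=O)Oc1ccc(I)cc1 | intermediate
14 | methyl acrylate | C=CC(=O)OC | starting material
15 | methyl (E)‑3‑(4‑acetoxyphenyl)acrylate | COC(=O)/C=C/c1ccc(OC(C)=O)cc1 | intermediate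
16 | methyl (2R*,3S*)‑3‑(4‑acetoxyphenyl)‑2,3‑dibromopropanoate (racemic; one enantiomer drawn) | COC(=O)[C@@H](Br)[C@@H](Br)c1ccc(OC(C)=O)cc1 | intermediate
17 | methyl (Z)‑3‑(4‑acetoxyphenyl)‑2‑bromoacrylate | COC(=O)/C(Br)=C/c1ccc(OC(C)=O)cc1 | intermediate
18 | (Z)‑2‑bromo‑3‑(4‑hydroxyphenyl)acrylic acid | OC(=O)/C(Br)=C/c1ccc(O)cc1 | intermediate
19 | prismatomerin | COC(=O)C1=CO[C@@H]2O[C@H]3/C(=C\c4ccc(O)cc4)C(=O)O[C@]34C=C[C@H]1[C@H]24 | target

## Summary

Total step count: 15.
Longest linear sequence: 10 steps (1 → 2 → 3 → 4 → 6 → 7 → 8 → 9 → 10 → 11 → 19). The bromo‑acid branch (steps 10–14) is 5 steps and joins in step 15.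

Steps most likely to fail:

1. **Step 15 (proposed new Pd heteroannulation).** Risks are insertion at the C6=C7 end of the diene, β‑hydride elimination to a Heck diene, and protonation of the dienol ether. Fallback with known chemistry:
   - epoxidise the enol ether of 11 from the convex face with DMDO;
   - open the anomeric epoxide syn at C10 with the zinc or aluminium acetylide of 4‑(TIPSO)phenylacetylene (made from 4‑iodophenol by silylation, Sonogashira coupling with TMS‑acetylene and desilylation), giving the C8 tertiary alcohol;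
   - close the (E)‑arylidene spiro‑lactone by Pd‑catalysed cyclocarbonylation of the homopropargylic alcohol (syn alkoxycarbonyl‑palladation, protonolysis);
   - remove TIPS with TBAF/AcOH.
2. **Step 9 (dienol ether acetal closure).** Risks are Gassman elimination at C1 towards C9, and trapping of the C10 cation by the benzyl alcohol by‑product. Fallback: keep the ring open. Convert 10 to its TBS dienol ether (TBSOTf/Et3N), build the lactone on this acyclic 1‑silyloxy diene, and close the C1–O–C10 acetal last by acid‑mediated desilylation and transacetalisation with loss of BnOH.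
3. **Step 5 (regioselective enol triflate).** The risk is deprotonation at the ring‑fusion carbon C5 instead of C3. Fallback: go through the isolable thermodynamic silyl enol ether on the oxygen side (TMSOTf/Et3N), then regiospecific enolate release (MeLi) and triflation (PhNTf2), so the C3=C4 regiochemistry is fixed before the triflate is made.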